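## Retrosynthetic overview

1. The acetate goes on last. The (R)-carbinol C–C bond comes from an asymmetric Ni/Cr coupling of a ring-bearing 2-triflyloxy-1-alkene with a butenolide aldehyde.
2. The (4R,5R)-cyclohexenone half comes from an achiral, mirror-symmetric 4,4-disubstituted 3,5-dimethylcyclohexa-2,5-dienone. One enantioselective copper hydride 1,4-reduction sets the quaternary and the tertiary centre together.
3. That dienone is the former benzene ring of 3,4,5-trimethylphenol: O-methylation, Birch reduction, Diels–Alder/retro-aldol with methyl vinyl ketone (quaternary carbon), then DDQ (stereochemistry deliberately erased).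
4. The chain half starts from 3-bromofuran: Heck reaction with allyl alcohol, isopropenyl Grignard addition, singlet oxygen/borohydride conversion of the furan into the butenolide, Claisen rearrangement (E-alkene and aldehyde).
5. Ring order: no ring is built. The carbocycle is the reduced and re-oxidised phenol ring (steps 1–6), the butenolide is the oxidised furan ring (step 9), and both are complete before the coupling.

Assumption: the SMILES is read as (4R,5R) in the ring (C1 = ring carbonyl, C4 = quaternary carbon, C5 = CH(CH3)) and R at the acetate carbon. The hand of each chiral ligand is the one that gives this sense and is fixed by a calibration run.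

## Route

Step 1
Reactants: 1 3,4,5-trimethylphenol
Product: 2 5-methoxy-1,2,3-trimethylbenzene
Conditions: MeI, K2CO3, acetone, reflux
Reagents that add atoms: iodomethane (CI)
Why: Williamson O-methylation of the phenoxide gives the anisole needed for the Birch reduction, and no stereocentre is formed.

Step 2
Reactants: 2 5-methoxy-1,2,3-trimethylbenzene
Product: 3 rac-1-methoxy-3,4,5-trimethylcyclohexa-1,4-diene
Conditions: Li, NH3(l), THF, t-BuOH, −78 → −33 °C; NH4Cl
Reagents that add atoms: none
Why: Birch reduction of an alkylated anisole protonates ortho and meta to the methoxy group, so the methoxy group and two of the three methyl groups stay on double bonds and the aromatic ring is broken; the one new stereocentre is racemic and is removed in step 4.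

Step 3
Reactants: 3 rac-1-methoxy-3,4,5-trimethylcyclohexa-1,4-diene, 4 but-3-en-2-one
Product: 7 rac-3,4,5-trimethyl-4-(3-oxobutyl)cyclohex-2-en-1-one, via conjugated methoxydiene 5 (not isolated), via Diels–Alder adduct 6 (not isolated)
Conditions: RhCl(PPh3)3 (1 mol%), PhMe, 80 °C; then 4 (3 equiv), hydroquinone (cat.), 110 °C, sealed tube; then 2 M HCl, THF–H2O, 40 °C
Reagents that add atoms: water (O)
Why: the rhodium catalyst moves the isolated double bond into conjugation, the 1-methoxydiene then undergoes an ortho-selective Diels–Alder reaction that bonds the CH2 terminus of 4 to the methyl-bearing diene terminus (creating the quaternary carbon), and aqueous acid cleaves the bridgehead β-methoxy ketone by retro-aldol fragmentation and hydrolyses the methyl enol ether to the enone (the Birch diene annulation long used for 4-methyl-4-(3-oxobutyl)cyclohexenones); the ring stereocentres form racemic, with the chain mainly anti to the neighbouring methyl group, and are erased in step 4.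

Step 4
Reactants: 7 rac-3,4,5-trimethyl-4-(3-oxobutyl)cyclohex-2-en-1-one
Product: 8 3,4,5-trimethyl-4-(3-oxobutyl)cyclohexa-2,5-dien-1-one
Conditions: DDQ (1.3 equiv), 1,4-dioxane, 100 °C
Reagents that add atoms: none
Why: DDQ dehydrogenation of a cyclohexenone through its cross-conjugated dienol (the process that turns steroidal 4-en-3-ones into 1,4-dien-3-ones) can only add the second ring double bond because the gamma carbon is quaternary, and it removes both stereocentres to give an achiral dienone with a mirror plane.

Step 5
Reactants: 8 3,4,5-trimethyl-4-(3-oxobutyl)cyclohexa-2,5-dien-1-one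
Product: 10 4-(1,2,6-trimethyl-4-oxocyclohexa-2,5-dien-1-yl)but-1-en-2-yl trifluoromethanesulfonate, via potassium enolate 9 (not isolated)
Conditions: KN(SiMe3)2 (1.05 equiv), THF, −78 °C; then Comins' reagent (1.1 equiv), −78 °C; aq. NH4Cl
Reagents that add atoms: Comins' reagent, N-(5-chloropyridin-2-yl)-1,1,1-trifluoro-N-(trifluoromethylsulfonyl)methanesulfonamide (O=S(=O)(N(c1ccc(Cl)cn1)S(=O)(=O)C(F)(F)F)C(F)(F)F)
Why: kinetic deprotonation of the methyl ketone on its methyl side followed by fast O-triflation at −78 °C (enol triflate formation) gives the 1,1-disubstituted alkenyl triflate, because the dienone has no alpha hydrogen and its vinylogous methyl protons are removed more slowly; no stereocentre is formed.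

Step 6
Reactants: 10 4-(1,2,6-trimethyl-4-oxocyclohexa-2,5-dien-1-yl)but-1-en-2-yl trifluoromethanesulfonate
Product: 12 4-[(1R,6R)-1,2,6-trimethyl-4-oxocyclohex-2-en-1-yl]but-1-en-2-yl trifluoromethanesulfonate, via silyl dienol ether 11 (not isolated)
Conditions: Cu(OAc)2·H2O (5 mol%), (S)-DTBM-SEGPHOS (5.5 mol%), (EtO)2MeSiH (1.5 equiv), PhMe, 0 → 23 °C; then 1 M HCl, THF, 0 °C
Reagents that add atoms: none
Why: Proposed new method: the ligated copper hydride should add to only one of the two enantiotopic β-carbons, on the Si face of the carbon that becomes C5 (setting C5 as R), and because allylic 1,3-strain against both flanking vinylic methyl groups locks the first chain bond over one ring face, hydride should arrive anti to the chain, which fixes the quaternary C4 as R and the two methyl groups trans, while the silyl dienol ether 11 is not an enone and so resists a second reduction; the closest known reaction type is the asymmetric copper hydride conjugate reduction of β-methylcyclohexenones such as isophorone.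

Step 7
Reactants: 13 3-bromofuran, 14 prop-2-en-1-ol
Product: 15 3-(furan-3-yl)propanal
Conditions: Pd(OAc)2 (3 mol%), n-Bu4NCl, NaHCO3, DMF, 60 °C
Reagents that add atoms: none
Why: Heck arylation of allyl alcohol under Jeffery conditions puts the furyl group on the terminal carbon, and β-hydride elimination toward the carbinol gives the enol and hence the saturated aldehyde; no stereocentre is formed.

Step 8
Reactants: 15 3-(furan-3-yl)propanal
Product: 16 rac-5-(furan-3-yl)-2-methylpent-1-en-3-ol
Conditions: CH2=C(CH3)MgBr (1.2 equiv), THF, −78 → 0 °C; aq. NH4Cl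
Reagents that add atoms: isopropenylmagnesium bromide (C=C(C)[Mg]Br)
Why: Grignard 1,2-addition to the aldehyde gives the allylic alcohol, and the carbinol centre is left racemic because it is destroyed in the Claisen step.

Step 9
Reactants: 16 rac-5-(furan-3-yl)-2-methylpent-1-en-3-ol
Product: 19 rac-4-(3-hydroxy-4-methylpent-4-en-1-yl)furan-2(5H)-one, via furan endoperoxide 17 (not isolated), via hydroxybutenolide 18 (not isolated)
Conditions: O2, tetraphenylporphyrin (cat.), hν, i-Pr2NEt, CH2Cl2, −78 °C; concentrate; NaBH4, EtOH, 0 °C; 1 M HCl to pH 2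
Reagents that add atoms: oxygen (O=O)
Why: singlet oxygen adds [4+2] to the furan far faster than it reacts with the 1,1-disubstituted alkene, the hindered amine removes the less hindered bridgehead hydrogen so that the endoperoxide opens (Kornblum–DeLaMare) to the 4-alkyl-5-hydroxybutenolide, and borohydride reduction of its open aldehyde form followed by acid lactonisation gives the 4-substituted butenolide; no new stereocentre is carried forward.

Step 10
Reactants: 19 rac-4-(3-hydroxy-4-methylpent-4-en-1-yl)furan-2(5H)-one
Product: 21 (4E)-4-methyl-7-(5-oxo-2,5-dihydrofuran-3-yl)hept-4-enal, via allyl vinyl ether 20 (not isolated)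
Conditions: ethyl vinyl ether (solvent), Hg(OAc)2 (0.2 equiv), 35 °C; concentrate; PhMe, 130 °C, sealed tube
Reagents that add atoms: ethyl vinyl ether (C=COCC)
Why: mercury-catalysed transvinylation followed by an aliphatic Claisen rearrangement through a chair transition state with the side chain pseudo-equatorial gives the aldehyde and the (E)-trisubstituted alkene (about 9:1 E:Z expected, minor isomer removed on silver nitrate silica), and the racemic carbinol centre disappears.

Step 11
Reactants: 12 4-[(1R,6R)-1,2,6-trimethyl-4-oxocyclohex-2-en-1-yl]but-1-en-2-yl trifluoromethanesulfonate, 21 (4E)-4-methyl-7-(5-oxo-2,5-dihydrofuran-3-yl)hept-4-enal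
Product: 22 4-[(3E,7R)-7-hydroxy-4-methyl-8-methylidene-10-[(1R,6R)-1,2,6-trimethyl-4-oxocyclohex-2-en-1-yl]dec-3-en-1-yl]furan-2(5H)-one
Conditions: CrCl2 (10 mol%), Kishi-type chiral oxazoline sulfonamide ligand (11 mol%), proton sponge (11 mol%), NiCl2·(2,9-dimethyl-1,10-phenanthroline) (2 mol%), Mn powder, Cp2ZrCl2, LiCl, MeCN, 23 °C; aqueous work-up
Reagents that add atoms: none
Why: in this Nozaki–Hiyama–Kishi coupling zerovalent nickel inserts into the alkenyl triflate, the alkenyl group passes to trivalent chromium and adds only to the aldehyde (ring enone and butenolide are inert), and the chiral sulfonamide on chromium directs attack to one aldehyde face to give the R carbinol under reagent control, the ring stereocentres being too remote to interfere.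

Step 12
Reactants: 22 4-[(3E,7R)-7-hydroxy-4-methyl-8-methylidene-10-[(1R,6R)-1,2,6-trimethyl-4-oxocyclohex-2-en-1-yl]dec-3-en-1-yl]furan-2(5H)-one
Product: 23 (3E,7R)-4-methyl-8-methylidene-1-(5-oxo-2,5-dihydrofuran-3-yl)-10-[(1R,6R)-1,2,6-trimethyl-4-oxocyclohex-2-en-1-yl]dec-3-en-7-yl acetate
Conditions: Ac2O, pyridine, DMAP (cat.), CH2Cl2, 0 → 23 °C
Reagents that add atoms: acetic anhydride (CC(=O)OC(C)=O)
Why: DMAP-catalysed acetylation of the secondary allylic alcohol proceeds with retention at carbon, and the enone, butenolide and alkenes are inert.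

## Compound list

1 | 3,4,5-trimethylphenol | Cc1cc(O)cc(C)c1C | starting material
2 | 5-methoxy-1,2,3-trimethylbenzene | COc1cc(C)c(C)c(C)c1 | intermediate
3 | rac-1-methoxy-3,4,5-trimethylcyclohexa-1,4-diene | COC1=CC(C)C(C)=C(C)C1 | intermediate
4 | but-3-en-2-one (methyl vinyl ketone) | CC(=O)C=C | starting material
5 | rac-1-methoxy-3,4,5-trimethylcyclohexa-1,3-diene (not isolated) | COC1=CC(C)=C(C)C(C)C1 | intermediate
6 | 1-(1-methoxy-4,5,8-trimethylbicyclo[2.2.2]oct-5-en-2-yl)ethan-1-one (racemic diastereomer mixture; not isolated) | COC12C(C(C)=O)CC(C)(C(C)=C1)C(C)C2 | intermediate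
7 | rac-3,4,5-trimethyl-4-(3-oxobutyl)cyclohex-2-en-1-one (chain mainly trans to the C5 methyl) | CC(=O)CCC1(C)C(C)=CC(=O)CC1C | intermediate
8 | 3,4,5-trimethyl-4-(3-oxobutyl)cyclohexa-2,5-dien-1-one (achiral) | CC(=O)CCC1(C)C(C)=CC(=O)C=C1C | intermediate
9 | potassium 4-(1,2,6-trimethyl-4-oxocyclohexa-2,5-dien-1-yl)but-1-en-2-olate (not isolated) | [K+].[O-]C(=C)CCC1(C)C(C)=CC(=O)C=C1C | intermediate
10 | 4-(1,2,6-trimethyl-4-oxocyclohexa-2,5-dien-1-yl)but-1-en-2-yl trifluoromethanesulfonate (achiral) | C=C(CCC1(C)C(C)=CC(=O)C=C1C)OS(=O)(=O)C(F)(F)F | intermediate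
11 | 4-[(1R,6R)-4-{[diethoxy(methyl)silyl]oxy}-1,2,6-trimethylcyclohexa-2,4-dien-1-yl]but-1-en-2-yl trifluoromethanesulfonate (not isolated) | C=C(CC[C@@]1(C)C(C)=CC(O[Si](C)(OCC)OCC)=C[C@H]1C)OS(=O)(=O)C(F)(F)F | intermediate
12 | 4-[(1R,6R)-1,2,6-trimethyl-4-oxocyclohex-2-en-1-yl]but-1-en-2-yl trifluoromethanesulfonate | C=C(CC[C@@]1(C)C(C)=CC(=O)C[C@H]1C)OS(=O)(=O)C(F)(F)F | intermediate
13 | 3-bromofuran | Brc1ccoc1 | starting material
14 | prop-2-en-1-ol (allyl alcohol) | C=CCO | starting material
15 | 3-(furan-3-yl)propanal | O=CCCc1ccoc1 | intermediate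
16 | rac-5-(furan-3-yl)-2-methylpent-1-en-3-ol | C=C(C)C(O)CCc1ccoc1 | intermediate
17 | 4-methyl-1-(2,3,7-trioxabicyclo[2.2.1]hept-5-en-5-yl)pent-4-en-3-ol (furan endoperoxide; not isolated) | C=C(C)C(O)CCC1=CC2OOC1O2 | intermediate
18 | 5-hydroxy-4-(3-hydroxy-4-methylpent-4-en-1-yl)furan-2(5H)-one (not isolated) | C=C(C)C(O)CCC1=CC(=O)OC1O | intermediate
19 | rac-4-(3-hydroxy-4-methylpent-4-en-1-yl)furan-2(5H)-one | C=C(C)C(O)CCC1=CC(=O)OC1 | intermediate
20 | 4-[3-(ethenyloxy)-4-methylpent-4-en-1-yl]furan-2(5H)-one (not isolated) | C=COC(CCC1=CC(=O)OC1)C(C)=C | intermediate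
21 | (4E)-4-methyl-7-(5-oxo-2,5-dihydrofuran-3-yl)hept-4-enal | O=CCC/C(C)=C/CCC1=CC(=O)OC1 | intermediate
22 | 4-[(3E,7R)-7-hydroxy-4-methyl-8-methylidene-10-[(1R,6R)-1,2,6-trimethyl-4-oxocyclohex-2-en-1-yl]dec-3-en-1-yl]furan-2(5H)-one | C=C(CC[C@@]1(C)C(C)=CC(=O)C[C@H]1C)[C@@H](CC/C(C)=C/CCC1=CC(=O)OC1)O | intermediate
23 | (3E,7R)-4-methyl-8-methylidene-1-(5-oxo-2,5-dihydrofuran-3-yl)-10-[(1R,6R)-1,2,6-trimethyl-4-oxocyclohex-2-en-1-yl]dec-3-en-7-yl acetate | C=C(CC[C@@]1(C)C(C)=CC(=O)C[C@H]1C)[C@@H](CC/C(C)=C/CCC1=CC(=O)OC1)OC(C)=O | target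

## Step count and risks

Total step count: 12. Longest linear sequence: 8 steps (steps 1–6, 11 and 12, from 1 to 23).

**Step 6 (most likely to fail).** The β-carbon carries a methyl group and sits next to a quaternary carbon, so the bulky catalyst may be slow. The diastereoselectivity rests on the conformational lock of the chain and has not been measured. The alkenyl triflate must also survive the hydride.
Fallback: setting out from 10, the dienone is reduced once with the small achiral hydride cluster [(Ph3P)CuH]6 (benzene, 23 °C, acid work-up); the same anti-to-chain bias should give the trans-dimethyl racemate. Preparative chiral SFC then splits it into 12 and its mirror image, the (4S,5S)-enone triflate F1. F1 is returned to 10 with DDQ as in step 4 and recycled. The route is rejoined at 12.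

**Step 3.** The Diels–Alder reaction has to form a quaternary carbon at a fully substituted diene terminus flanked by two more methyl-bearing carbons, and it may stall or let 4 polymerise.
Fallback: setting out from 3, aqueous oxalic acid gives 3,4,5-trimethylcyclohex-2-en-1-one F2. Soft enolisation (t-BuMe2SiOTf, Et3N) gives the extended silyl dienol ether F3. A Lewis-acid vinylogous Mukaiyama–Michael addition to 4 (TiCl4 or catalytic t-BuMe2SiOTf, CH2Cl2, −78 °C) then makes the same ring-to-chain bond stepwise at low temperature and gives the silyl enol ether F4, which aqueous acid hydrolyses to 7. The route is rejoined at 7.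

**Step 11.** Enantiofacial control by the chromium ligand on an unbranched aldehyde may be incomplete, and the two carbinol epimers would be hard to separate because the ring stereocentres are remote.

Further compounds
F1 | step 6 | 4-[(1S,6S)-1,2,6-trimethyl-4-oxocyclohex-2-en-1-yl]but-1-en-2-yl trifluoromethanesulfonate | C=C(CC[C@]1(C)C(C)=CC(=O)C[C@@H]1C)OS(=O)(=O)C(F)(F)F
F2 | step 3 | rac-3,4,5-trimethylcyclohex-2-en-1-one | CC1CC(=O)C=C(C)C1C
F3 | step 3 | rac-tert-butyl(dimethyl)[(3,4,5-trimethylcyclohexa-1,3-dien-1-yl)oxy]silane | CC1CC(O[Si](C)(C)C(C)(C)C)=CC(C)=C1C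
F4 | step 3 | rac-4-{3-[(tert-butyldimethylsilyl)oxy]but-2-en-1-yl}-3,4,5-trimethylcyclohex-2-en-1-one | CC(O[Si](C)(C)C(C)(C)C)=CCC1(C)C(C)=CC(=O)CC1C
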